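The numbers were drawn at random within sensible limits; the rest is arithmetic.

A small charge of precatalyst has to turn a racemate over, but the partner must release it first and it must then escape the added ligand.

    free catalyst + added ligand ⇌ idle complex, settled at all times (K1 = 548 M⁻¹, ΔH1 = −69.0 kJ mol⁻¹)
    partner + free catalyst + left-handed substrate → free catalyst + left-handed product (k2 = 67.7 M⁻² s⁻¹, Ea2 = 36.0 kJ mol⁻¹)
    partner + free catalyst + right-handed substrate → free catalyst + right-handed product (k3 = 27.4 M⁻² s⁻¹, Ea3 = 45.0 kJ mol⁻¹)
    left-handed substrate ⇌ right-handed substrate (k4 = 2.67 s⁻¹, Ea4 = 67.0 kJ mol⁻¹)
    free catalyst → spent catalyst (k5 = 0.00732 s⁻¹, Ea5 = 105 kJ mol⁻¹)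
    partner + precatalyst → free catalyst + spent reagent (k6 = 0.111 M⁻¹ s⁻¹, Ea6 = 58.0 kJ mol⁻¹)
    (constants at 70 °C)

the same everywhere: left-handed substrate 0.27 M; partner 0.675 M; precatalyst 2.7 mM; added ligand 4.0 mM; right-handed substrate 0.27 M; time 10 s
- eta: temperature 100 °C
- alpha: temperature 40 °C
- theta: temperature 70 °C

- the best flask by amount of left-handed product, in percent of the left-handed substrate and right-handed substrate together charged; "all alike" if 1.5 percentage points covers them all (eta / alpha / theta / all alike)
- amount of left-handed product at the end, in percent of the left-handed substrate and right-handed substrate together charged, eta
- amount of left-handed product at the end, in percent of the left-handed substrate and right-handed substrate together charged, alpha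
- amount of left-handed product at the end, in percent of the left-handed substrate and right-handed substrate together charged, theta

- free catalyst is single-handed; left-handed substrate and right-handed substrate are mirror images of each other, charged as a racemate, each of them at the stated concentration
- all constants are for 70 °C and move with temperature by the activation energies and enthalpies

Reckon the coldest flask, alpha, one process at a time, with every amount as a fraction of its charge. Begin with the main step alone and pretend the charged catalyst is free from the start. At 40 °C, left-handed substrate then reacts at the pseudo-first-order rate 0.0368 s⁻¹. It is half of the substrates charged, and its relaxation half-life with the right-handed form, 1.23 s, is shorter than the run. Hold left-handed substrate at its charge and draw a straight line over 10 s: that gives 18.4%, a starting figure for the later steps to cut down.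

Now add release. Its time at the charged partner is 93.6 s, longer than the run, so the released fraction climbs in a line to 10.7%. Its average is half of that, which cuts the number to 0.984%.

Now add the ligand. Its binding constant at 40 °C is 5560 M⁻¹, and 4.0 mM of ligand leaves 4.30% of the released catalyst working. Call this the free share: one over one plus the binding constant times the ligand charged. It brings alpha to 0.0424%, far below the half of the substrates that left-handed substrate makes up, so holding it at its charge stands. Catalyst death takes 4640 s here, far longer than the run, so drop it.

The same share is 31.3% in theta and 76.1% in eta, the highest of the three. Pick eta, but stop the arithmetic there: its catalyst death time, 7.09 s, is shorter than the run, and the straight lines fail.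

The forecast also picks eta, with 32% for eta, 5.6% for theta and 0.045% for alpha, which is above my figure. Its ground: “Heat speeds activation and frees catalyst from the exothermic ligand binding”.

The simulation puts eta first, with 33.6%, against 5.84% for theta and 0.0426% for alpha. In alpha, release crept on with precatalyst still at 89.9% after 10.0 s, while free catalyst at 0.465% stood beside idle complex at 9.67%, a free share of 4.59%. In eta, free catalyst fell from 44.7% at 5.00 s to 33.1% at 10.0 s as spent catalyst reached 52.0%. Cut alpha's ligand to 0.0016 M and the free share becomes 10.1%, which scales alpha's result to 0.100%; that neighbour flask read 0.106%.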